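**Retrosynthetic overview**

1. The strategy rests on the 1,2-dioxane ring (O1–O2–C3–C4–C5–C6). Its C3 CH2CO2H arm, C4 methyl and C6 side chain (C7 onward) lie on one face, so dioxygen is added across C3 and C6 of a (3E,5E) C3=C4–C5=C6 diene, and C4 is then set by diimide reduction of the C4=C5 ring alkene from the face opposite both chains.
2. C1 acid ⇐ C1 acetoxy alcohol (late oxidation). C9=C10 (E) ⇐ Julia–Kocienski olefination of the dioxane aldehyde (C1–C9) with a 1-phenyltetrazolyl sulfone (C10–C14 plus phenyl), placed after the diimide step so that no side-chain alkene meets diimide.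
3. Diene (C1–C9) ⇐ (S)-3-bromo-2-methylpropan-1-ol (C7–C9, carries C8): acetylide displacement, two zirconium-catalysed methylaluminations around a Sonogashira coupling (both E-alkenes), oxirane opening (C1–C2), acetylation.
4. Sulfone ⇐ (R,E)-1-phenylbut-2-en-1-ol by Johnson–Claisen rearrangement (sets C12 and the C13=C14 E-alkene), reduction, Mitsunobu thioetherification, S-oxidation.
5. Ring order: the 3,6-dihydro-1,2-dioxine is the only ring formed (step 8) and is saturated to the 1,2-dioxane in step 9; the phenyl ring is bought.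

Key step: step 8

Remark on the chemistry: chain carbons are numbered C1 (carboxyl) to C14 (benzylic alkene carbon). The facial selectivity of the cycloaddition relative to C8 is expected to be low, so step 8 should give two ring diastereomers; only the wanted one is numbered, and the pair is carried together and separated after step 9.

**Route**

Step 1
Reactants: 1 (2S)-3-bromo-2-methylpropan-1-ol
Product: 2 [(2S)-3-bromo-2-methylpropoxy](tert-butyl)dimethylsilane
Conditions: TBSCl, imidazole, CH2Cl2, 0 °C → rt
Reagents that add atoms: tert-butyldimethylsilyl chloride, CC(C)(C)[Si](C)(C)Cl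
Why: Silylation of a primary alcohol (silyl ether formation) should be clean and leaves the stereocentre untouched.

Step 2
Reactants: 2 [(2S)-3-bromo-2-methylpropoxy](tert-butyl)dimethylsilane; 3 lithium acetylide–ethane-1,2-diamine complex
Product: 4 tert-butyl(dimethyl){[(2R)-2-methylpent-4-yn-1-yl]oxy}silane
Conditions: LiC≡CH·H2NCH2CH2NH2, DMSO, 0 °C → rt
Reagents that add atoms: none
Why: SN2 displacement of the primary bromide by acetylide in a dipolar aprotic solvent should give the terminal alkyne directly; the β-stereocentre is not involved, and its descriptor changes from S to R only through the priority rules.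

Step 3
Reactants: 4 tert-butyl(dimethyl){[(2R)-2-methylpent-4-yn-1-yl]oxy}silane; 5 trimethylaluminium
Product: 7 tert-butyl{[(2R,4E)-5-iodo-2,4-dimethylpent-4-en-1-yl]oxy}dimethylsilane, via alkenylalane 6 (not isolated)
Conditions: Me3Al, (C5H5)2ZrCl2 (0.25 equiv), CH2Cl2, 0 °C → rt; then I2, THF, −30 → 0 °C
Reagents that add atoms: iodine, II
Why: Zirconium-catalysed methylalumination (Negishi carboalumination) adds methyl and aluminium syn with aluminium on the terminal carbon, and iodinolysis with retention should give the (E)-alkenyl iodide that fixes the C5=C6 geometry.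

Step 4
Reactants: 7 tert-butyl{[(2R,4E)-5-iodo-2,4-dimethylpent-4-en-1-yl]oxy}dimethylsilane; 8 ethynyltrimethylsilane
Product: 9 tert-butyl{[(2R,4E)-2,4-dimethyl-7-(trimethylsilyl)hept-4-en-6-yn-1-yl]oxy}dimethylsilane
Conditions: Pd(PPh3)2Cl2 (cat.), CuI (cat.), Et3N, THF, rt
Reagents that add atoms: none
Why: Sonogashira coupling, in which oxidative addition of the alkenyl iodide to zerovalent palladium and the following steps proceed with retention, should keep the E alkene.

Step 5
Reactants: 9 tert-butyl{[(2R,4E)-2,4-dimethyl-7-(trimethylsilyl)hept-4-en-6-yn-1-yl]oxy}dimethylsilane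
Product: 10 tert-butyl{[(2R,4E)-2,4-dimethylhept-4-en-6-yn-1-yl]oxy}dimethylsilane
Conditions: K2CO3, MeOH, rt
Reagents that add atoms: none
Why: Base-mediated methanolysis of the alkynyl C–Si bond (protodesilylation) should free the terminal alkyne while the silyl ether on oxygen survives.

Step 6
Reactants: 10 tert-butyl{[(2R,4E)-2,4-dimethylhept-4-en-6-yn-1-yl]oxy}dimethylsilane; 5 trimethylaluminium; 11 oxirane
Product: 14 (3E,5E,8R)-9-[(tert-butyldimethylsilyl)oxy]-4,6,8-trimethylnona-3,5-dien-1-ol, via dienylalane 12 (not isolated), via lithium alanate 13 (not isolated)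
Conditions: Me3Al, (C5H5)2ZrCl2 (0.5 equiv), ClCH2CH2Cl, rt; volatiles removed; n-BuLi, hexane–THF, −78 → 0 °C; oxirane, 0 °C → rt; then H2O
Reagents that add atoms: none
Why: A second zirconium-catalysed methylalumination on the terminal alkyne of the enyne places methyl on C4 and aluminium on C3 syn, and the derived alanate should open oxirane with retention at the alkenyl carbon (alkenylalanate epoxide opening), which sets the 3E alkene and adds C1–C2.

Step 7
Reactants: 14 (3E,5E,8R)-9-[(tert-butyldimethylsilyl)oxy]-4,6,8-trimethylnona-3,5-dien-1-ol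
Product: 15 (3E,5E,8R)-9-[(tert-butyldimethylsilyl)oxy]-4,6,8-trimethylnona-3,5-dien-1-yl acetate
Conditions: Ac2O, pyridine, DMAP (cat.), CH2Cl2, 0 °C → rt
Reagents that add atoms: acetic anhydride, CC(=O)OC(C)=O
Why: Acylation of the primary alcohol (esterification) should be clean and removes a free hydroxyl that could steer or intercept singlet oxygen.

Step 8
Reactants: 15 (3E,5E,8R)-9-[(tert-butyldimethylsilyl)oxy]-4,6,8-trimethylnona-3,5-dien-1-yl acetate; 16 dioxygen
Product: 17 2-[(3S,6R)-6-[(2R)-3-[(tert-butyldimethylsilyl)oxy]-2-methylpropyl]-4,6-dimethyl-3,6-dihydro-1,2-dioxin-3-yl]ethyl acetate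
Conditions: O2 (1 atm), 5,10,15,20-tetraphenylporphyrin (cat.), CH2Cl2, white LED (> 400 nm), −20 °C
Reagents that add atoms: none
Why: Photosensitised singlet oxygen should add to the s-cis rotamer of the (3E,5E)-diene in a concerted suprafacial [4+2] cycloaddition, the dioxygen counterpart of the Diels–Alder reaction and the known route from acyclic 1,3-dienes to endoperoxides, forming the C3–O and C6–O bonds together. The six-membered 3,6-dihydro-1,2-dioxine ring is thus closed by an intermolecular cycloaddition in which both ring bonds to oxygen form in one step. C3 and C6 are set relative to each other by the diene geometry: C2 and C7 are the outside groups of the E,E-diene, so suprafacial addition places them cis on the ring. Their sense relative to C8 is controlled only weakly by that remote centre, so both facial isomers are expected and the (3S,6R) isomer is the one carried on. The step needs cycloaddition to outrun the ene reaction at the two trisubstituted alkenes; the C4 methyl disfavours the s-trans rotamer by allylic strain against the inside C6 methyl, which should keep the diene near the reactive s-cis geometry. The silyl ether and the acetate are inert, and no other alkene is present.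

Step 9
Reactants: 17 2-[(3S,6R)-6-[(2R)-3-[(tert-butyldimethylsilyl)oxy]-2-methylpropyl]-4,6-dimethyl-3,6-dihydro-1,2-dioxin-3-yl]ethyl acetate
Product: 18 2-[(3S,4S,6R)-6-[(2R)-3-[(tert-butyldimethylsilyl)oxy]-2-methylpropyl]-4,6-dimethyl-1,2-dioxan-3-yl]ethyl acetate
Conditions: KO2CN=NCO2K (large excess, in portions), AcOH, CH2Cl2–MeOH, 0 °C → rt; then preparative HPLC
Reagents that add atoms: none
Why: Diimide reduction transfers two hydrogens concertedly and syn to the C4=C5 alkene without touching the O–O bond; delivery to the face opposite the C3 arm and the C6 chain should push the C4 methyl onto their face (C4 = S), and the acidic medium avoids base-induced Kornblum–DeLaMare cleavage.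

Step 10
Reactants: 18 2-[(3S,4S,6R)-6-[(2R)-3-[(tert-butyldimethylsilyl)oxy]-2-methylpropyl]-4,6-dimethyl-1,2-dioxan-3-yl]ethyl acetate
Product: 19 2-[(3S,4S,6R)-6-[(2R)-3-hydroxy-2-methylpropyl]-4,6-dimethyl-1,2-dioxan-3-yl]ethyl acetate
Conditions: HF·pyridine, pyridine, THF, 0 °C → rt
Reagents that add atoms: none
Why: Fluoride-driven cleavage of the Si–O bond (desilylation) under buffered, non-basic conditions should leave the acetate and the peroxide intact.

Step 11
Reactants: 19 2-[(3S,4S,6R)-6-[(2R)-3-hydroxy-2-methylpropyl]-4,6-dimethyl-1,2-dioxan-3-yl]ethyl acetate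
Product: 20 2-[(3S,4S,6S)-4,6-dimethyl-6-[(2R)-2-methyl-3-oxopropyl]-1,2-dioxan-3-yl]ethyl acetate
Conditions: Dess–Martin periodinane, NaHCO3, CH2Cl2, 0 °C → rt
Reagents that add atoms: none
Why: Dess–Martin oxidation is mild and buffered, so the C8 centre α to the new aldehyde should not epimerise and the O–O bond is not attacked (the C6 descriptor changes to S only through the priority rules).

Step 12
Reactants: 21 (2E)-but-2-enal; 22 phenylmagnesium bromide
Product: 23 rac-(2E)-1-phenylbut-2-en-1-ol
Conditions: THF, −78 → 0 °C; then H2O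
Reagents that add atoms: none
Why: Grignard reagents add 1,2 to enals, which should give the racemic allylic alcohol with the E alkene kept.

Step 13
Reactants: 23 rac-(2E)-1-phenylbut-2-en-1-ol
Product: 24 (1R,2E)-1-phenylbut-2-en-1-ol
Conditions: Ti(OiPr)4, D-(−)-diisopropyl tartrate, t-BuOOH (0.6 equiv), 4 Å molecular sieves, CH2Cl2, −20 °C
Reagents that add atoms: none
Why: In the Sharpless kinetic resolution with the D-(−)-tartrate the S enantiomer should be epoxidised much faster, so the R alcohol is recovered and its configuration is selected by the chiral titanium–tartrate catalyst.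

Step 14
Reactants: 24 (1R,2E)-1-phenylbut-2-en-1-ol; 25 triethyl orthoacetate
Product: 27 ethyl (3S,4E)-3-methyl-5-phenylpent-4-enoate, via ketene acetal 26 (not isolated)
Conditions: CH3C(OEt)3, EtCO2H (cat.), 135 °C, EtOH distilled off
Reagents that add atoms: none
Why: In the Johnson–Claisen rearrangement the chair transition state with phenyl pseudo-equatorial forms the new C–C bond on the alkene face from which the C–O bond leaves, so the carbinol chirality should be transferred to C12 (S) and the styrenyl alkene should form as E.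

Step 15
Reactants: 27 ethyl (3S,4E)-3-methyl-5-phenylpent-4-enoate
Product: 28 (3S,4E)-3-methyl-5-phenylpent-4-en-1-ol
Conditions: LiAlH4, Et2O, 0 °C; then H2O
Reagents that add atoms: none
Why: Hydride reduction of the ester should give the primary alcohol without touching the alkene or the stereocentre.

Step 16
Reactants: 28 (3S,4E)-3-methyl-5-phenylpent-4-en-1-ol; 29 1-phenyl-1H-tetrazole-5-thiol
Product: 30 5-{[(3S,4E)-3-methyl-5-phenylpent-4-en-1-yl]sulfanyl}-1-phenyl-1H-tetrazole
Conditions: PPh3, diisopropyl azodicarboxylate, THF, 0 °C → rt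
Reagents that add atoms: none
Why: Mitsunobu thioetherification of a primary alcohol with the acidic tetrazole thiol should proceed cleanly at the unbranched carbon.

Step 17
Reactants: 30 5-{[(3S,4E)-3-methyl-5-phenylpent-4-en-1-yl]sulfanyl}-1-phenyl-1H-tetrazole
Product: 31 5-{[(3S,4E)-3-methyl-5-phenylpent-4-en-1-yl]sulfonyl}-1-phenyl-1H-tetrazole
Conditions: (NH4)6Mo7O24·4H2O (cat.), 30% H2O2, EtOH, 0 °C → rt
Reagents that add atoms: hydrogen peroxide, OO
Why: Molybdate-catalysed peroxide oxidation takes the sulfide to the sulfone and should be chemoselective over the styrenyl alkene.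

Step 18
Reactants: 20 2-[(3S,4S,6S)-4,6-dimethyl-6-[(2R)-2-methyl-3-oxopropyl]-1,2-dioxan-3-yl]ethyl acetate; 31 5-{[(3S,4E)-3-methyl-5-phenylpent-4-en-1-yl]sulfonyl}-1-phenyl-1H-tetrazole
Product: 33 2-[(3S,4S,6R)-4,6-dimethyl-6-[(2R,3E,6S,7E)-2,6-dimethyl-8-phenylocta-3,7-dien-1-yl]-1,2-dioxan-3-yl]ethyl acetate, via potassium sulfonyl carbanion 32 (not isolated)
Conditions: 31, KN(SiMe3)2, DME, −78 °C; then 20, −78 °C → rt
Reagents that add atoms: none
Why: In the Julia–Kocienski olefination the premetalated tetrazolyl sulfone adds to the aldehyde and Smiles rearrangement with loss of SO2 and the tetrazololate should give the C9=C10 alkene, E-selective with potassium in DME; premetalation keeps free amide base away from the peroxide and the epimerisable C8, and the sulfone is placed on the side-chain piece because a C9 carbanion on the dioxane piece could attack the O–O bond.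

Step 19
Reactants: 33 2-[(3S,4S,6R)-4,6-dimethyl-6-[(2R,3E,6S,7E)-2,6-dimethyl-8-phenylocta-3,7-dien-1-yl]-1,2-dioxan-3-yl]ethyl acetate
Product: 34 2-[(3S,4S,6R)-4,6-dimethyl-6-[(2R,3E,6S,7E)-2,6-dimethyl-8-phenylocta-3,7-dien-1-yl]-1,2-dioxan-3-yl]ethan-1-ol
Conditions: K2CO3, MeOH, 0 °C
Reagents that add atoms: none
Why: Mild methanolysis (transesterification) should remove the acetate; a saturated dialkyl peroxide without an activated α-hydrogen should tolerate carbonate at low temperature.

Step 20
Reactants: 34 2-[(3S,4S,6R)-4,6-dimethyl-6-[(2R,3E,6S,7E)-2,6-dimethyl-8-phenylocta-3,7-dien-1-yl]-1,2-dioxan-3-yl]ethan-1-ol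
Product: 36 2-[(3S,4S,6R)-4,6-dimethyl-6-[(2R,3E,6S,7E)-2,6-dimethyl-8-phenylocta-3,7-dien-1-yl]-1,2-dioxan-3-yl]acetic acid (target CNP0179089.2), via aldehyde 35 (not isolated)
Conditions: TEMPO (cat.), PhI(OAc)2, MeCN–H2O, 0 °C → rt
Reagents that add atoms: water, O
Why: The oxoammonium (TEMPO/PhI(OAc)2) oxidation takes the primary alcohol to the aldehyde and its hydrate on to the acid under non-basic conditions, so the β-peroxy carbonyl should not eliminate and the two alkenes and the O–O bond should be untouched.

**Compound list**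

1 | (2S)-3-bromo-2-methylpropan-1-ol | OC[C@H](C)CBr | starting material
2 | [(2S)-3-bromo-2-methylpropoxy](tert-butyl)dimethylsilane | CC(C)(C)[Si](C)(C)OC[C@H](C)CBr | intermediate
3 | lithium acetylide–ethane-1,2-diamine complex | [Li]C#C.NCCN | starting material
4 | tert-butyl(dimethyl){[(2R)-2-methylpent-4-yn-1-yl]oxy}silane | CC(C)(C)[Si](C)(C)OC[C@H](C)CC#C | intermediate
5 | trimethylaluminium | C[Al](C)C | starting material
6 | tert-butyl{[(2R,4E)-5-(dimethylalumanyl)-2,4-dimethylpent-4-en-1-yl]oxy}dimethylsilane (alkenylalane) | CC(C)(C)[Si](C)(C)OC[C@H](C)C/C(C)=C/[Al](C)C | intermediate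
7 | tert-butyl{[(2R,4E)-5-iodo-2,4-dimethylpent-4-en-1-yl]oxy}dimethylsilane | CC(C)(C)[Si](C)(C)OC[C@H](C)C/C(C)=C/I | intermediate
8 | ethynyltrimethylsilane | C#C[Si](C)(C)C | starting material
9 | tert-butyl{[(2R,4E)-2,4-dimethyl-7-(trimethylsilyl)hept-4-en-6-yn-1-yl]oxy}dimethylsilane | CC(C)(C)[Si](C)(C)OC[C@H](C)C/C(C)=C/C#C[Si](C)(C)C | intermediate
10 | tert-butyl{[(2R,4E)-2,4-dimethylhept-4-en-6-yn-1-yl]oxy}dimethylsilane | CC(C)(C)[Si](C)(C)OC[C@H](C)C/C(C)=C/C#C | intermediate
11 | oxirane | C1CO1 | starting material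
12 | tert-butyl{[(2R,4E,6E)-7-(dimethylalumanyl)-2,4,6-trimethylhepta-4,6-dien-1-yl]oxy}dimethylsilane (dienylalane) | CC(C)(C)[Si](C)(C)OC[C@H](C)C/C(C)=C/C(C)=C/[Al](C)C | intermediate
13 | lithium butyl{(1E,3E,6R)-7-[(tert-butyldimethylsilyl)oxy]-2,4,6-trimethylhepta-1,3-dien-1-yl}dimethylaluminate (lithium alanate) | CC(C)(C)[Si](C)(C)OC[C@H](C)C/C(C)=C/C(C)=C/[Al-](C)(C)CCCC.[Li+] | intermediate
14 | (3E,5E,8R)-9-[(tert-butyldimethylsilyl)oxy]-4,6,8-trimethylnona-3,5-dien-1-ol | CC(C)(C)[Si](C)(C)OC[C@H](C)C/C(C)=C/C(C)=C/CCO | intermediate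
15 | (3E,5E,8R)-9-[(tert-butyldimethylsilyl)oxy]-4,6,8-trimethylnona-3,5-dien-1-yl acetate | CC(C)(C)[Si](C)(C)OC[C@H](C)C/C(C)=C/C(C)=C/CCOC(C)=O | intermediate
16 | dioxygen (used as singlet oxygen) | O=O | starting material
17 | 2-[(3S,6R)-6-[(2R)-3-[(tert-butyldimethylsilyl)oxy]-2-methylpropyl]-4,6-dimethyl-3,6-dihydro-1,2-dioxin-3-yl]ethyl acetate | CC(C)(C)[Si](C)(C)OC[C@H](C)C[C@]1(C)C=C(C)[C@H](CCOC(C)=O)OO1 | intermediate
18 | 2-[(3S,4S,6R)-6-[(2R)-3-[(tert-butyldimethylsilyl)oxy]-2-methylpropyl]-4,6-dimethyl-1,2-dioxan-3-yl]ethyl acetate | CC(C)(C)[Si](C)(C)OC[C@H](C)C[C@]1(C)C[C@H](C)[C@H](CCOC(C)=O)OO1 | intermediate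
19 | 2-[(3S,4S,6R)-6-[(2R)-3-hydroxy-2-methylpropyl]-4,6-dimethyl-1,2-dioxan-3-yl]ethyl acetate | OC[C@H](C)C[C@]1(C)C[C@H](C)[C@H](CCOC(C)=O)OO1 | intermediate
20 | 2-[(3S,4S,6S)-4,6-dimethyl-6-[(2R)-2-methyl-3-oxopropyl]-1,2-dioxan-3-yl]ethyl acetate | O=C[C@H](C)C[C@]1(C)C[C@H](C)[C@H](CCOC(C)=O)OO1 | intermediate
21 | (2E)-but-2-enal | C/C=C/C=O | starting material
22 | phenylmagnesium bromide | Br[Mg]c1ccccc1 | starting material
23 | rac-(2E)-1-phenylbut-2-en-1-ol | C/C=C/C(O)c1ccccc1 | intermediate
24 | (1R,2E)-1-phenylbut-2-en-1-ol | C/C=C/[C@@H](O)c1ccccc1 | intermediate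
25 | triethyl orthoacetate (1,1,1-triethoxyethane) | CC(OCC)(OCC)OCC | starting material
26 | {(1R,2E)-1-[(1-ethoxyethenyl)oxy]but-2-en-1-yl}benzene (ketene acetal) | C=C(OCC)O[C@H](/C=C/C)c1ccccc1 | intermediate
27 | ethyl (3S,4E)-3-methyl-5-phenylpent-4-enoate | C[C@H](/C=C/c1ccccc1)CC(=O)OCC | intermediate
28 | (3S,4E)-3-methyl-5-phenylpent-4-en-1-ol | C[C@H](/C=C/c1ccccc1)CCO | intermediate
29 | 1-phenyl-1H-tetrazole-5-thiol | Sc1nnnn1-c1ccccc1 | starting material
30 | 5-{[(3S,4E)-3-methyl-5-phenylpent-4-en-1-yl]sulfanyl}-1-phenyl-1H-tetrazole | C[C@H](/C=C/c1ccccc1)CCSc1nnnn1-c1ccccc1 | intermediate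
31 | 5-{[(3S,4E)-3-methyl-5-phenylpent-4-en-1-yl]sulfonyl}-1-phenyl-1H-tetrazole | C[C@H](/C=C/c1ccccc1)CCS(=O)(=O)c1nnnn1-c1ccccc1 | intermediate
32 | potassium (3S,4E)-3-methyl-5-phenyl-1-[(1-phenyl-1H-tetrazol-5-yl)sulfonyl]pent-4-en-1-ide (potassium sulfonyl carbanion) | C[C@H](/C=C/c1ccccc1)C[CH-]S(=O)(=O)c1nnnn1-c1ccccc1.[K+] | intermediate
33 | 2-[(3S,4S,6R)-4,6-dimethyl-6-[(2R,3E,6S,7E)-2,6-dimethyl-8-phenylocta-3,7-dien-1-yl]-1,2-dioxan-3-yl]ethyl acetate | C[C@H](/C=C/c1ccccc1)C/C=C/[C@H](C)C[C@]1(C)C[C@H](C)[C@H](CCOC(C)=O)OO1 | intermediate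
34 | 2-[(3S,4S,6R)-4,6-dimethyl-6-[(2R,3E,6S,7E)-2,6-dimethyl-8-phenylocta-3,7-dien-1-yl]-1,2-dioxan-3-yl]ethan-1-ol | C[C@H](/C=C/c1ccccc1)C/C=C/[C@H](C)C[C@]1(C)C[C@H](C)[C@H](CCO)OO1 | intermediate
35 | 2-[(3S,4S,6R)-4,6-dimethyl-6-[(2R,3E,6S,7E)-2,6-dimethyl-8-phenylocta-3,7-dien-1-yl]-1,2-dioxan-3-yl]acetaldehyde | C[C@H](/C=C/c1ccccc1)C/C=C/[C@H](C)C[C@]1(C)C[C@H](C)[C@H](CC=O)OO1 | intermediate
36 | 2-[(3S,4S,6R)-4,6-dimethyl-6-[(2R,3E,6S,7E)-2,6-dimethyl-8-phenylocta-3,7-dien-1-yl]-1,2-dioxan-3-yl]acetic acid | C[C@H](/C=C/c1ccccc1)C/C=C/[C@H](C)C[C@]1(C)C[C@H](C)[C@H](CC(=O)O)OO1 | target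

**Step count and risks**

Total step count: 20 (11 steps to aldehyde 20, 6 steps to sulfone 31, 3 steps after their union).
Longest linear sequence: 14 steps (steps 1–11 and 18–20).

Steps most likely to fail:

1. Step 8 (singlet-oxygen cycloaddition). The ene reaction at the two trisubstituted alkenes (hydrogen abstraction from the C4 and C6 methyls or the C2 and C7 methylenes) may outrun the cycloaddition, and the weak facial bias costs material as the unwanted ring diastereomer. Fallback: abandon singlet oxygen and close the same ring with ground-state dioxygen under cation-radical chain catalysis. Diene 15 is treated with O2 and catalytic [(4-BrC6H4)3N]SbCl6 in CH2Cl2 at −78 °C; the diene cation radical takes up triplet oxygen and the peroxyl cation closes onto the other diene terminus, a known oxygenation of electron-rich conjugated dienes that has no ene channel. Because this pathway is stepwise, the cis C3/C6 relationship would have to be confirmed. The fallback sets out from 15 and comes back to the route at 17; it makes no new compound.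

2. Step 9 (diimide reduction). Hydrogen transfer to the trisubstituted ring alkene may stall while diimide disproportionates, or hydrogen may be delivered to both faces so that C4 epimers form. Fallback: replace the reagent-based hydrogen transfer by heterogeneous catalytic hydrogenation. Dihydrodioxine 17 is stirred under H2 (1 atm) over PtO2 in EtOAc at 0 °C and stopped after one equivalent of uptake; the surface should take the alkene from the same open face, and hindered secondary/tertiary dialkyl peroxides can outlast short alkene hydrogenations on platinum, although O–O hydrogenolysis to the 1,4-diol is the competing process to watch on a small scale first. The fallback sets out from 17 and comes back at 18; it makes no new compound.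

3. Step 18 (Julia–Kocienski olefination). Enolisation of the aldehyde may epimerise C8, the sulfonyl carbanion may attack the O–O bond or the acetate, or E/Z control may be poor. Fallback: form C9=C10 by alkene cross-metathesis, which needs no sulfonyl carbanion. Aldehyde 20 is methylenated (Ph3PCH3Br, KN(SiMe3)2, THF, −78 → 0 °C) to 2-[(3S,4S,6R)-4,6-dimethyl-6-[(2R)-2-methylbut-3-en-1-yl]-1,2-dioxan-3-yl]ethyl acetate F1. Ester 27 is reduced with i-Bu2AlH (CH2Cl2, −78 °C) to (3S,4E)-3-methyl-5-phenylpent-4-enal F2, which is methylenated in the same way to [(1E,3S)-3-methylhexa-1,5-dien-1-yl]benzene F3. Cross-metathesis of F1 with an excess of F3 (second-generation Hoveyda–Grubbs catalyst, CH2Cl2, 40 °C) should give mainly the E-alkene; the ruthenium carbene tolerates dialkyl peroxides, and the styrenyl alkene of F3, being 1,2-disubstituted with an allylic branch, should react far more slowly than the two terminal alkenes. The fallback sets out from 20 (and from 27) and comes back to the route at 33.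

**Further compounds**

F0 | step 8 | none | none
F0 | step 9 | none | none
F1 | step 18 | 2-[(3S,4S,6R)-4,6-dimethyl-6-[(2R)-2-methylbut-3-en-1-yl]-1,2-dioxan-3-yl]ethyl acetate | C=C[C@H](C)C[C@]1(C)C[C@H](C)[C@H](CCOC(C)=O)OO1
F2 | step 18 | (3S,4E)-3-methyl-5-phenylpent-4-enal | C[C@H](/C=C/c1ccccc1)CC=O
F3 | step 18 | [(1E,3S)-3-methylhexa-1,5-dien-1-yl]benzene | C[C@H](/C=C/c1ccccc1)CC=C
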